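The route rests on cutting ring C of the flavanone at the O1–C8a aryl ether bond. C8a is an sp2 carbon of ring A wedged between C8 (OMe) and C4a, so it can carry a bromine through the sequence while the lone stereocentre C2 is set earlier as a benzylic carbinol. One copper-catalysed intramolecular O-arylation then closes the pyran ring without breaking the C2–O bond, so the S configuration passes into the product unchanged. The precursor is an open-chain anti (1S,3S)-1,3-diarylpropane-1,3-diol bearing the ortho-bromo ring A, a benzyl-protected ring B phenol and a free C4 carbinol, made by double asymmetric hydrogenation of a 1,3-diketone.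

Key step: step 6

Assumption (remark on the chemistry): both starting materials are purchased. The (R)-BINAP ruthenium catalyst is taken to reduce each aryl ketone with the facial sense it shows for simple aryl β-dicarbonyl compounds, which corresponds to S at both carbinol carbons because aryl outranks CH2. Should a trial run show the opposite sense, (S)-BINAP would be used.

Step 1
Reactants: 1 2-bromo-3,4-dimethoxybenzaldehyde
Product: 2 1-(2-bromo-3,4-dimethoxyphenyl)ethan-1-ol (racemic)
Conditions: MeMgBr (1.2 equiv), THF, 0 °C; then aq. NH4Cl
Reagents that add atoms: methylmagnesium bromide, C[Mg]Br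
Why: Grignard 1,2-addition to the aryl aldehyde is far faster at 0 °C than magnesium–halogen exchange at the hindered C–Br bond, and the new carbinol centre may stay racemic because it is oxidised in step 2.

Step 2
Reactants: 2 1-(2-bromo-3,4-dimethoxyphenyl)ethan-1-ol
Product: 3 1-(2-bromo-3,4-dimethoxyphenyl)ethan-1-one
Conditions: activated MnO2 (excess), CH2Cl2, rt
Reagents that add atoms: none
Why: Heterogeneous MnO2 oxidation is selective for benzylic alcohols and should leave the aryl bromide and the methyl ethers untouched.

Step 3
Reactants: 4 methyl 3-hydroxy-4,5-dimethoxybenzoate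
Product: 5 methyl 3-(benzyloxy)-4,5-dimethoxybenzoate
Conditions: BnBr, K2CO3, DMF, 60 °C
Reagents that add atoms: benzyl bromide, BrCc1ccccc1
Why: Williamson ether synthesis, in which the phenoxide formed by K2CO3 is benzylated by SN2 displacement while the methyl ester is stable to carbonate; the benzyl ether masks the only phenol so that it cannot compete as a nucleophile in the copper step.

Step 4
Reactants: 3 1-(2-bromo-3,4-dimethoxyphenyl)ethan-1-one; 5 methyl 3-(benzyloxy)-4,5-dimethoxybenzoate
Product: 6 1-[3-(benzyloxy)-4,5-dimethoxyphenyl]-3-(2-bromo-3,4-dimethoxyphenyl)propane-1,3-dione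
Conditions: NaH (2.5 equiv), THF, 65 °C; then 1 M HCl
Reagents that add atoms: none
Why: Crossed Claisen condensation, in which the sodium enolate of the methyl ketone acylates the non-enolisable aryl ester and irreversible deprotonation of the 1,3-diketone by the second equivalent of NaH pulls the equilibrium forward; the aryl bromide is inert to NaH.

Step 5
Reactants: 6 1-[3-(benzyloxy)-4,5-dimethoxyphenyl]-3-(2-bromo-3,4-dimethoxyphenyl)propane-1,3-dione
Product: 7 (1S,3S)-3-[3-(benzyloxy)-4,5-dimethoxyphenyl]-1-(2-bromo-3,4-dimethoxyphenyl)propane-1,3-diol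
Conditions: H2 (50 bar), Ru2Cl4[(R)-BINAP]2(NEt3) (1 mol%), EtOH/CH2Cl2, 50 °C
Reagents that add atoms: none
Why: Noyori asymmetric hydrogenation of a chelating 1,3-diketone by the (R)-BINAP divalent ruthenium catalyst, where the ligand fixes the hydride face at each carbonyl (S at both) and the first carbinol reinforces anti delivery in the second reduction, so the anti (1S,3S) diol should dominate and would be freed of any syn isomer by crystallisation or chromatography; this homogeneous catalyst should touch neither the aryl bromide nor the benzyl ether.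

Step 6
Reactants: 7 (1S,3S)-3-[3-(benzyloxy)-4,5-dimethoxyphenyl]-1-(2-bromo-3,4-dimethoxyphenyl)propane-1,3-diol
Product: 8 (2S,4S)-2-[3-(benzyloxy)-4,5-dimethoxyphenyl]-7,8-dimethoxychroman-4-ol (2,4-cis)
Conditions: CuI (10 mol%), 3,4,7,8-tetramethyl-1,10-phenanthroline (20 mol%), Cs2CO3 (2 equiv), toluene, 110 °C, Ar
Reagents that add atoms: none
Why: Ullmann-type C–O coupling: Cs2CO3 deprotonates the ring-B carbinol, the alkoxide binds phenanthroline-ligated monovalent copper, oxidative addition of the neighbouring C–Br bond gives a trivalent copper aryl alkoxide, and reductive elimination forges O1–C8a. The closest known reaction type is the copper-catalysed cyclisation of 3-(2-haloaryl)propan-1-ols, including 1-(2-bromoaryl)propane-1,3-diols, to chromans and chroman-4-ols. Ring C closes as a six-membered ring by intramolecular ipso substitution at the sp2 carbon C8a (formally 6-exo-trig, through a seven-membered cupracycle). No stereocentre is made: the C–O bond of the ring-B carbinol is never cleaved, so C2 stays S, and C4 is a spectator. The step needs chemoselection between the two hydroxyls and freedom from β-hydride-driven hydrodebromination; the first is enforced by geometry, since the hydroxyl on the carbon attached to ring A could reach C8a only through a strained four-membered benzoxete, and the second is addressed by using copper under argon in toluene in place of palladium. Keeping C4 at the alcohol level also means that no enolisable β-alkoxy ketone meets the base, so ring opening and dehydration by E1cB pathways cannot intervene.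

Step 7
Reactants: 8 (2S,4S)-2-[3-(benzyloxy)-4,5-dimethoxyphenyl]-7,8-dimethoxychroman-4-ol
Product: 9 (2S)-2-[3-(benzyloxy)-4,5-dimethoxyphenyl]-7,8-dimethoxychroman-4-one
Conditions: Dess–Martin periodinane, pyridine, CH2Cl2, 0 °C to rt
Reagents that add atoms: none
Why: Dess–Martin oxidation of the secondary benzylic alcohol to the aryl ketone, buffered by pyridine so that the acid-labile chroman-4-ol is not ionised and the new flavanone is neither enolised nor ring-opened, which leaves C2 unepimerised.

Step 8
Reactants: 9 (2S)-2-[3-(benzyloxy)-4,5-dimethoxyphenyl]-7,8-dimethoxychroman-4-one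
Product: 10 (2S)-2-(3-hydroxy-4,5-dimethoxyphenyl)-7,8-dimethoxychroman-4-one (target)
Conditions: H2 (1 atm), 10% Pd/C, EtOAc, rt
Reagents that add atoms: none
Why: Catalytic hydrogenolysis of the aryl benzyl ether under neutral conditions, where O-debenzylation should be much faster than reduction of the aryl ketone or cleavage of the cyclic benzylic C2–O1 bond; no base is present, so C2 should stay S.

Compound list
1 | 2-bromo-3,4-dimethoxybenzaldehyde | COc1ccc(C=O)c(Br)c1OC | starting material
2 | 1-(2-bromo-3,4-dimethoxyphenyl)ethan-1-ol (racemic) | COc1ccc(C(C)O)c(Br)c1OC | intermediate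
3 | 1-(2-bromo-3,4-dimethoxyphenyl)ethan-1-one | COc1ccc(C(C)=O)c(Br)c1OC | intermediate
4 | methyl 3-hydroxy-4,5-dimethoxybenzoate | COC(=O)c1cc(O)c(OC)c(OC)c1 | starting material
5 | methyl 3-(benzyloxy)-4,5-dimethoxybenzoate | COC(=O)c1cc(OCc2ccccc2)c(OC)c(OC)c1 | intermediate
6 | 1-[3-(benzyloxy)-4,5-dimethoxyphenyl]-3-(2-bromo-3,4-dimethoxyphenyl)propane-1,3-dione | COc1cc(C(=O)CC(=O)c2ccc(OC)c(OC)c2Br)cc(OCc2ccccc2)c1OC | intermediate
7 | (1S,3S)-3-[3-(benzyloxy)-4,5-dimethoxyphenyl]-1-(2-bromo-3,4-dimethoxyphenyl)propane-1,3-diol | COc1cc([C@@H](O)C[C@H](O)c2ccc(OC)c(OC)c2Br)cc(OCc2ccccc2)c1OC | intermediate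
8 | (2S,4S)-2-[3-(benzyloxy)-4,5-dimethoxyphenyl]-7,8-dimethoxychroman-4-ol | COc1cc([C@@H]2C[C@H](O)c3ccc(OC)c(OC)c3O2)cc(OCc2ccccc2)c1OC | intermediate
9 | (2S)-2-[3-(benzyloxy)-4,5-dimethoxyphenyl]-7,8-dimethoxychroman-4-one | COc1cc([C@@H]2CC(=O)c3ccc(OC)c(OC)c3O2)cc(OCc2ccccc2)c1OC | intermediate
10 | (2S)-2-(3-hydroxy-4,5-dimethoxyphenyl)-7,8-dimethoxychroman-4-one | COc1cc([C@@H]2CC(=O)c3ccc(OC)c(OC)c3O2)cc(O)c1OC | target

Total step count: 8
Longest linear sequence: 7 steps (1 to 10 through steps 1, 2, 4, 5, 6, 7 and 8)

Steps most likely to fail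

Step 6. Oxidative addition at the doubly ortho-substituted C–Br bond may be sluggish, and the neighbouring benzylic alkoxide may divert the catalyst into hydrodebromination or alcohol oxidation by β-hydride transfer. The fallback sets out from diketone 6 and inverts the order of ring closure and stereocentre installation. CuI and K2CO3 in DMF at 110 °C should cyclise the enol oxygen of 6 onto the brominated carbon, an O-arylation assisted by the ortho carbonyl, to give 2-[3-(benzyloxy)-4,5-dimethoxyphenyl]-7,8-dimethoxy-4H-chromen-4-one F1. Enantioselective hydrogenation of this flavone would follow, using the chiral ruthenium N-heterocyclic carbene catalyst generated from [Ru(cod)(2-methylallyl)2], the imidazolinium salt SINpEt·HBF4 and KOtBu under H2 pressure, with the ligand enantiomer chosen for the 2S series. It is expected to reduce the C2=C3 bond and the carbonyl from the same face and so deliver the cis chroman-4-ol 8, where the route is rejoined before step 7. Any C4 epimer or flavanone 9 formed alongside converges in step 7.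

Step 5. The double reduction of the strongly enolised, ortho-hindered diaryl diketone may stall, lose anti selectivity or lose facial control at the ring-B carbonyl, and the electron-rich benzylic carbinols may ionise in the alcoholic medium; each would lower the enantiomeric purity at the future C2. The fallback sets out from ketone 3 and builds the two carbinols one at a time. Claisen–Schmidt condensation of 3 with purchased 3-(benzyloxy)-4,5-dimethoxybenzaldehyde F2 (KOH, EtOH, rt) should give (E)-3-[3-(benzyloxy)-4,5-dimethoxyphenyl]-1-(2-bromo-3,4-dimethoxyphenyl)prop-2-en-1-one F3. Copper-catalysed asymmetric conjugate borylation (CuCl, NaOtBu, a Josiphos-type ligand of the enantiomer that gives the S product, B2pin2, MeOH, THF, rt) should give (3S)-3-[3-(benzyloxy)-4,5-dimethoxyphenyl]-1-(2-bromo-3,4-dimethoxyphenyl)-3-(4,4,5,5-tetramethyl-1,3,2-dioxaborolan-2-yl)propan-1-one F4. Oxidation with NaBO3·4H2O in THF/H2O, which proceeds with retention, should give (3S)-3-[3-(benzyloxy)-4,5-dimethoxyphenyl]-1-(2-bromo-3,4-dimethoxyphenyl)-3-hydroxypropan-1-one F5. Evans–Saksena reduction with Me4NBH(OAc)3 in MeCN/AcOH at −20 °C, by intramolecular hydride delivery, should then give the anti diol 7, where the route is rejoined before step 6.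

Step 8. Over-reduction may compete with O-debenzylation, either by hydrogenolytic opening of the benzylic C2–O1 bond or by hydrogenation of the aryl ketone. The fallback sets out from 9 and removes the benzyl group without any reductant. BCl3 with pentamethylbenzene as cation scavenger in CH2Cl2 at −78 °C cleaves aryl benzyl ethers in preference to aryl methyl ethers and should give the target 10 directly. This fallback makes no new compound (F0).

Further compounds
F1 | step 6 | 2-[3-(benzyloxy)-4,5-dimethoxyphenyl]-7,8-dimethoxy-4H-chromen-4-one | COc1cc(-c2cc(=O)c3ccc(OC)c(OC)c3o2)cc(OCc2ccccc2)c1OC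
F2 | step 5 | 3-(benzyloxy)-4,5-dimethoxybenzaldehyde | COc1cc(C=O)cc(OCc2ccccc2)c1OC
F3 | step 5 | (E)-3-[3-(benzyloxy)-4,5-dimethoxyphenyl]-1-(2-bromo-3,4-dimethoxyphenyl)prop-2-en-1-one | COc1cc(/C=C/C(=O)c2ccc(OC)c(OC)c2Br)cc(OCc2ccccc2)c1OC
F4 | step 5 | (3S)-3-[3-(benzyloxy)-4,5-dimethoxyphenyl]-1-(2-bromo-3,4-dimethoxyphenyl)-3-(4,4,5,5-tetramethyl-1,3,2-dioxaborolan-2-yl)propan-1-one | COc1cc([C@@H](B2OC(C)(C)C(C)(C)O2)CC(=O)c2ccc(OC)c(OC)c2Br)cc(OCc2ccccc2)c1OC
F5 | step 5 | (3S)-3-[3-(benzyloxy)-4,5-dimethoxyphenyl]-1-(2-bromo-3,4-dimethoxyphenyl)-3-hydroxypropan-1-one | COc1cc([C@@H](O)CC(=O)c2ccc(OC)c(OC)c2Br)cc(OCc2ccccc2)c1OC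
F0 | step 8 | none | none
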